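The route rests on a late C3–O disconnection in ring C. The key step exploits the C3 methylene of the flavanone, which lies alpha to the C4 ketone and next to the C2 stereocentre bearing ring B: a flavanone 3-hydroxylase replaces the C3 hydrogen trans to ring B by hydroxyl in one operation, setting C3 and leaving the free ring B hydroquinone alone. The precursor is (2S)-2',5'-dihydroxy-4',5,6,7-tetramethoxyflavanone, assembled by Claisen–Schmidt condensation and oxa-Michael closure, resolved as its bis(benzyl) ether and debenzylated. O-Methylation of the new hydroxyl, with ring B briefly benzylated, then gives the target.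

Key step: step 7

Assumption: a flavanone 3-hydroxylase homologue or evolved variant that accepts the 5,6,7-trimethoxy ring A is found by screening and is used as a clarified Escherichia coli lysate.

Remark: ring B goes through step 7 as the free hydroquinone because the natural substrates of this enzyme class are free polyphenols, including readily oxidised catechol and pyrogallol flavanones.

Remark: the enzyme is given the resolved (2S)-flavanone, not the racemate, so the unreactive enantiomer neither competes for the active site nor has to be separated from the polar product.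

Step 1
Reactants: 1 3,4,5-trimethoxyphenol; 2 acetic acid
Product: 3 1-(6-hydroxy-2,3,4-trimethoxyphenyl)ethan-1-one
Conditions: AcOH, BF3·OEt2, 85 °C; then H2O
Reagents that add atoms: none
Why: BF3-promoted Friedel–Crafts C-acetylation of the phenol (Fries-type ortho-acylation) can only occur at the two equivalent ring positions ortho to the hydroxyl, the para position being blocked by methoxy, and the acyl group that has entered deactivates the ring against a second acylation.

Step 2
Reactants: 4 methoxyhydroquinone
Product: 5 1,4-bis(benzyloxy)-2-methoxybenzene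
Conditions: BnBr, K2CO3, DMF, 60 °C, N2
Reagents that add atoms: benzyl bromide, BrCc1ccccc1
Why: Williamson etherification of both phenoxides with a reactive benzylic bromide should be clean, and the nitrogen atmosphere keeps the hydroquinone from air oxidation in base.

Step 3
Reactants: 5 1,4-bis(benzyloxy)-2-methoxybenzene
Product: 7 2,5-bis(benzyloxy)-4-methoxybenzaldehyde, via aryl iminium salt 6 (not isolated)
Conditions: POCl3, DMF, 0 to 70 °C; then ice-water
Reagents that add atoms: N,N-dimethylformamide, CN(C)C=O; water, O
Why: Vilsmeier–Haack formylation attacks the most nucleophilic ring carbon, C5, which is para to the methoxy group and ortho to a benzyloxy group, as in the formylation of 1,2,4-trialkoxybenzenes, whereas C3 is flanked by two ethers and C6 is activated by one ortho oxygen only; the iminium salt 6 is hydrolysed to the aldehyde on quenching.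

Step 4
Reactants: 3 1-(6-hydroxy-2,3,4-trimethoxyphenyl)ethan-1-one; 7 2,5-bis(benzyloxy)-4-methoxybenzaldehyde
Product: 9 racemic 2',5'-bis(benzyloxy)-4',5,6,7-tetramethoxyflavanone, via 2'-hydroxychalcone 8 (not isolated)
Conditions: KOH, EtOH/H2O, rt; then AcOH (to neutrality), reflux
Reagents that add atoms: none
Why: Claisen–Schmidt aldol condensation gives the (E)-2'-hydroxychalcone, and after buffering with acetate the 2'-phenol adds to the enone in a 6-endo oxa-Michael cyclisation that the 6'-methoxy group favours by twisting the chalcone carbonyl out of conjugation; C2 forms as a racemate.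

Step 5
Reactants: 9 racemic 2',5'-bis(benzyloxy)-4',5,6,7-tetramethoxyflavanone
Product: 10 (2S)-2',5'-bis(benzyloxy)-4',5,6,7-tetramethoxyflavanone
Conditions: preparative supercritical fluid chromatography, amylose tris(3,5-dimethylphenylcarbamate) stationary phase, CO2/MeOH, 35 °C
Reagents that add atoms: none
Why: Resolution by chromatography on a polysaccharide chiral stationary phase is a routine way to separate flavanone enantiomers and makes or breaks no bond; the C2 configuration of the collected fraction would be assigned by circular dichroism, and the (2R) fraction can be returned to racemic 9 through chalcone 8 under the conditions of step 4.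

Step 6
Reactants: 10 (2S)-2',5'-bis(benzyloxy)-4',5,6,7-tetramethoxyflavanone
Product: 11 (2S)-2',5'-dihydroxy-4',5,6,7-tetramethoxyflavanone
Conditions: H2 (1 atm), 10% Pd/C, EtOAc/MeOH, rt; handled under argon
Reagents that add atoms: none
Why: Heterogeneous hydrogenolysis of aryl benzyl ethers over Pd/C at atmospheric pressure in a neutral solvent should be much faster than reduction of the aryl ketone or cleavage of the C2–O1 bond, and without acid or base the chalcone–flavanone equilibrium that would racemise C2 stays closed.

Step 7
Reactants: 11 (2S)-2',5'-dihydroxy-4',5,6,7-tetramethoxyflavanone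
Product: 12 (2R,3R)-3,2',5'-trihydroxy-4',5,6,7-tetramethoxyflavanone
Conditions: flavanone 3-hydroxylase (screened or evolved variant, cell lysate), FeSO4 (catalytic), disodium 2-oxoglutarate, sodium ascorbate, catalase, air, HEPES buffer pH 7.0, 5% DMSO, 30 °C
Reagents that add atoms: dioxygen, O=O
Why: 2-Oxoglutarate and O2 bind the divalent iron centre, oxidative decarboxylation gives succinate, CO2 and a tetravalent iron-oxo species, and this abstracts the C3 hydrogen anti to ring B and returns hydroxyl to the same face by radical rebound, so the C3–O bond forms with retention. The closest known reaction is the native conversion of (2S)-flavanones such as naringenin and eriodictyol into (2R,3R)-dihydroflavonols by this enzyme class. No ring is closed. The new C3 stereocenter is controlled by the active site, which should hold the (2S)-flavanone so that only the C3 hydrogen trans to the C2 aryl group faces the iron-oxo unit; C2 is untouched and its descriptor changes from S to R only because C3 gains priority. The step needs chemoselectivity for this one C–H bond over the ring B hydroquinone and the benzylic C2–H bond: the C4 ketone next to C3 and the (2S) configuration match the natural flavanone core, ring B is offered as free phenols like the natural polyphenolic substrates, and ascorbate together with catalase keeps it in the reduced state. Any (2R) material that arises by slow ring-opening racemisation in the buffer should not be accepted by the enzyme and is removed with the unreacted substrate.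

Step 8
Reactants: 12 (2R,3R)-3,2',5'-trihydroxy-4',5,6,7-tetramethoxyflavanone
Product: 13 (2R,3R)-2',5'-bis(benzyloxy)-3-hydroxy-4',5,6,7-tetramethoxyflavanone
Conditions: BnBr, K2CO3, DMF, 0 °C to rt, argon
Reagents that add atoms: benzyl bromide, BrCc1ccccc1
Why: Williamson benzylation in which K2CO3 deprotonates only the two phenols and not the far less acidic C3 ketol hydroxyl, so ring B is capped selectively; low temperature and exclusion of air limit enolisation and oxidation to the flavonol, and no bond to C2 or C3 is broken.

Step 9
Reactants: 13 (2R,3R)-2',5'-bis(benzyloxy)-3-hydroxy-4',5,6,7-tetramethoxyflavanone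
Product: 14 (2R,3R)-2',5'-bis(benzyloxy)-3,4',5,6,7-pentamethoxyflavanone
Conditions: MeOTf, 2,6-di-tert-butyl-4-methylpyridine, CH2Cl2, 0 °C to rt
Reagents that add atoms: methyl trifluoromethanesulfonate, COS(=O)(=O)C(F)(F)F
Why: SN2 O-methylation of the neutral secondary alcohol by the strong electrophile MeOTf, with a hindered pyridine as proton scavenger, avoids alkoxide or enolate formation, so the base-sensitive ketol should be methylated without epimerisation at C2 or C3.

Step 10
Reactants: 14 (2R,3R)-2',5'-bis(benzyloxy)-3,4',5,6,7-pentamethoxyflavanone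
Product: 15 (2R,3R)-2',5'-dihydroxy-3,4',5,6,7-pentamethoxyflavanone (target)
Conditions: H2 (1 atm), 10% Pd/C, EtOAc, rt
Reagents that add atoms: none
Why: Neutral catalytic hydrogenolysis of the two aryl benzyl ethers frees the ring B hydroquinone without acid or base, leaving the 3-methoxy ketone and the trans C2/C3 configuration intact.

Compound list
1 | 3,4,5-trimethoxyphenol | COc1cc(O)cc(OC)c1OC | starting material
2 | acetic acid | CC(=O)O | starting material
3 | 1-(6-hydroxy-2,3,4-trimethoxyphenyl)ethan-1-one (2'-hydroxy-4',5',6'-trimethoxyacetophenone) | CC(=O)c1c(O)cc(OC)c(OC)c1OC | intermediate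
4 | methoxyhydroquinone (2-methoxybenzene-1,4-diol) | COc1cc(O)ccc1O | starting material
5 | 1,4-bis(benzyloxy)-2-methoxybenzene | COc1cc(OCc2ccccc2)ccc1OCc1ccccc1 | intermediate
6 | N-[2,5-bis(benzyloxy)-4-methoxybenzylidene]-N-methylmethanaminium dichlorophosphate (aryl iminium salt, not isolated) | COc1cc(OCc2ccccc2)c(C=[N+](C)C)cc1OCc1ccccc1.[O-]P(=O)(Cl)Cl | intermediate
7 | 2,5-bis(benzyloxy)-4-methoxybenzaldehyde | COc1cc(OCc2ccccc2)c(C=O)cc1OCc1ccccc1 | intermediate
8 | (E)-3-[2,5-bis(benzyloxy)-4-methoxyphenyl]-1-(6-hydroxy-2,3,4-trimethoxyphenyl)prop-2-en-1-one (2'-hydroxychalcone, not isolated) | COc1cc(OCc2ccccc2)c(/C=C/C(=O)c2c(O)cc(OC)c(OC)c2OC)cc1OCc1ccccc1 | intermediate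
9 | racemic 2-[2,5-bis(benzyloxy)-4-methoxyphenyl]-5,6,7-trimethoxychroman-4-one (2',5'-bis(benzyloxy)-4',5,6,7-tetramethoxyflavanone) | COc1cc(OCc2ccccc2)c(C2Oc3cc(OC)c(OC)c(OC)c3C(=O)C2)cc1OCc1ccccc1 | intermediate
10 | (2S)-2-[2,5-bis(benzyloxy)-4-methoxyphenyl]-5,6,7-trimethoxychroman-4-one ((2S)-2',5'-bis(benzyloxy)-4',5,6,7-tetramethoxyflavanone) | COc1cc(OCc2ccccc2)c([C@H]2Oc3cc(OC)c(OC)c(OC)c3C(=O)C2)cc1OCc1ccccc1 | intermediate
11 | (2S)-2-(2,5-dihydroxy-4-methoxyphenyl)-5,6,7-trimethoxychroman-4-one ((2S)-2',5'-dihydroxy-4',5,6,7-tetramethoxyflavanone) | COc1cc(O)c([C@H]2Oc3cc(OC)c(OC)c(OC)c3C(=O)C2)cc1O | intermediate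
12 | (2R,3R)-3,2',5'-trihydroxy-4',5,6,7-tetramethoxyflavanone (2,3-trans) | COc1cc(O)c([C@H]2Oc3cc(OC)c(OC)c(OC)c3C(=O)[C@@H]2O)cc1O | intermediate
13 | (2R,3R)-2',5'-bis(benzyloxy)-3-hydroxy-4',5,6,7-tetramethoxyflavanone (2,3-trans) | COc1cc(OCc2ccccc2)c([C@H]2Oc3cc(OC)c(OC)c(OC)c3C(=O)[C@@H]2O)cc1OCc1ccccc1 | intermediate
14 | (2R,3R)-2',5'-bis(benzyloxy)-3,4',5,6,7-pentamethoxyflavanone (2,3-trans) | COc1cc(OCc2ccccc2)c([C@H]2Oc3cc(OC)c(OC)c(OC)c3C(=O)[C@@H]2OC)cc1OCc1ccccc1 | intermediate
15 | (2R,3R)-2-(2,5-dihydroxy-4-methoxyphenyl)-3,5,6,7-tetramethoxychroman-4-one (CNP0150769.1; 2,3-trans) | COc1cc(O)c([C@H]2Oc3cc(OC)c(OC)c(OC)c3C(=O)[C@@H]2OC)cc1O | target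

Total step count: 10. Longest linear sequence: 9 steps (4 → 5 → 7 → 9 → 10 → 11 → 12 → 13 → 14 → 15).

Steps most likely to fail

Risk 1, step 7. The non-natural 5,6,7-trimethoxy ring A and the 2'-hydroxyl may bind poorly, so that uncoupled decarboxylation of 2-oxoglutarate, iron-mediated autoxidation of ring B or further desaturation to the flavonol outrun the hydroxylation. The fallback builds the C3 oxygen by asymmetric epoxidation of a chalcone and sets out from 3 and 7. MOMCl and NaH in DMF at 0 °C cap the phenol of 3 to give the methoxymethyl ether of the acetophenone F1. Claisen–Schmidt condensation of this ether with 7 (KOH, EtOH, rt) gives the 2'-O-methoxymethyl chalcone F2, which cannot cyclise. Juliá–Colonna epoxidation with poly-L-leucine, urea–H2O2 and DBU in THF should then give the (2R,3S)-epoxy ketone F3. HCl in MeOH at 40 °C removes the acetal, and the freed phenol opens the epoxide at the benzylic carbon with inversion, so that ring C closes trans while the carbinol carbon keeps its configuration. This comes back to the route at 13, from which steps 9 and 10 follow unchanged.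

Risk 2, step 8. Under carbonate the ring B phenoxide ortho to C2 may push open the C2–O1 bond, or the ketol may enolise, which would lead to epimerisation, ring contraction or air oxidation to the flavonol. The fallback avoids phenoxide alkylation altogether and sets out from 12. tert-Butyldimethylsilyl chloride and imidazole in DMF at 0 °C should silylate only the two phenols, giving the bis(silyl) ether F4. MeOTf with 2,6-di-tert-butyl-4-methylpyridine then methylates the C3 hydroxyl to the 3-methoxy bis(silyl) ether F5. HF·pyridine in THF at 0 °C removes both silyl groups, which comes back to the route at the target 15.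

Risk 3, step 4. Condensation between a doubly ortho-substituted aryl methyl ketone and an electron-rich aldehyde may be slow, and the chalcone–flavanone equilibrium may stop short of completion. The fallback replaces condensation and conjugate addition by aldol addition and etherification and sets out from 3 and 7. The dianion of 3 (LiN(iPr)2, 2.2 equivalents, THF, −78 °C) adds to 7 to give the racemic beta-hydroxy ketone F6. An intramolecular Mitsunobu reaction (PPh3, DIAD, THF, 0 °C) then closes ring C by displacement of the activated benzylic alcohol by the phenol, which comes back to the route at 9.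

Further compounds
F1 | step 7 | 1-[2,3,4-trimethoxy-6-(methoxymethoxy)phenyl]ethan-1-one | CC(=O)c1c(OCOC)cc(OC)c(OC)c1OC
F2 | step 7 | (E)-3-[2,5-bis(benzyloxy)-4-methoxyphenyl]-1-[2,3,4-trimethoxy-6-(methoxymethoxy)phenyl]prop-2-en-1-one | COCOc1cc(OC)c(OC)c(OC)c1C(=O)/C=C/c1cc(OCc2ccccc2)c(OC)cc1OCc1ccccc1
F3 | step 7 | [(2R,3S)-3-[2,5-bis(benzyloxy)-4-methoxyphenyl]oxiran-2-yl][2,3,4-trimethoxy-6-(methoxymethoxy)phenyl]methanone | COCOc1cc(OC)c(OC)c(OC)c1C(=O)[C@@H]1O[C@H]1c1cc(OCc2ccccc2)c(OC)cc1OCc1ccccc1
F4 | step 8 | (2R,3R)-2',5'-bis(tert-butyldimethylsilyloxy)-3-hydroxy-4',5,6,7-tetramethoxyflavanone | COc1cc(O[Si](C)(C)C(C)(C)C)c([C@H]2Oc3cc(OC)c(OC)c(OC)c3C(=O)[C@@H]2O)cc1O[Si](C)(C)C(C)(C)C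
F5 | step 8 | (2R,3R)-2',5'-bis(tert-butyldimethylsilyloxy)-3,4',5,6,7-pentamethoxyflavanone | COc1cc(O[Si](C)(C)C(C)(C)C)c([C@H]2Oc3cc(OC)c(OC)c(OC)c3C(=O)[C@@H]2OC)cc1O[Si](C)(C)C(C)(C)C
F6 | step 4 | racemic 3-[2,5-bis(benzyloxy)-4-methoxyphenyl]-3-hydroxy-1-(6-hydroxy-2,3,4-trimethoxyphenyl)propan-1-one | COc1cc(OCc2ccccc2)c(C(O)CC(=O)c2c(O)cc(OC)c(OC)c2OC)cc1OCc1ccccc1
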